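## The problem

Compound 25 is a 2-arylbenzofuran without any stereocentre, so no centre has to be set or can steer another: the benzofuran (benzo ring A, furan ring B) carries a hydroxyl on C6 and a prenyl group on C7, and its C2 is bonded to C1' of a resorcinol ring C that has prenyl groups on both flanking carbons (C2', C6') and hydroxyls on C3' and C5'. The C2–C1' bond is therefore hemmed in by two ortho CH2 groups, which makes a late biaryl coupling at this bond unattractive. C7 lies between two oxygen-bearing carbons (C6 and C7a), a position that direct prenylation of a preformed benzofuranol does not address cleanly. Every prenyl group is ortho to a phenolic oxygen, so acid, electrophilic halogen, electrophilic metals, hydrogenation and strong oxidants threaten chroman formation or the trisubstituted alkenes; the free polyphenol is also air-sensitive in base, so the hydroxyls should travel as fluoride-labile silyl ethers and be released last. Ring C has a local mirror plane through C1' and C4', which allows its two prenyl groups to be introduced two-directionally. Ring A, read from C7a, shows the sequence oxygen (C7a), carbon substituent (C7), oxygen (C6), H (C5), H (C4), carbon arm (C3a), which is the pattern a vinylketene and a 1-siloxyalkyne deliver in a benzannulation, with the C7a oxygen free and the C6 oxygen silylated. If the arm on C3a is the alkyne that becomes C3 and C2, the free C7a hydroxyl sits ortho to it and ring B can be closed by addition across the triple bond.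

## Retrosynthesis

**Ring B last (25 ⇒ 23).** The O1–C2 bond and the three O–Si bonds are cut, leading back through the tetraol 24 to the o-alkynylphenol 23. Against the neighbouring cut at C2–C1', this one never requires a coupling at the doubly flanked C1'; the junction is an alkyne carbon until the last step. The precursor lacks ring B and has all hydroxyls but one masked. The forward reaction must be basic, because acid or electrophilic metals would engage the o-prenylphenols.

**Ring A by benzannulation (23 ⇒ 13 + 18).** Four bonds of ring A are cut together: C4–C5, C5–C6, C7–C7a and C3a–C7a. Making ring A from a preformed resorcinol would instead require a prenyl group between two oxygens that must then be told apart. The annulation places the prenyl group, the free hydroxyl, the silylated hydroxyl and the alkynyl arm in one operation through the polarity of its partners. The precursors are a linear enynyl diazoketone 13 and the siloxyalkyne 18. The forward reaction is a photochemical Wolff shift to vinylketene 19, a [2+2] cycloaddition with 18, and two electrocyclic steps.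

**Siloxyalkyne, C–O bond (18 ⇒ 16).** The O–C(sp) bond is cut, so that the ynol ether comes from the terminal alkyne 16 by oxygenation of its acetylide and O-silylation of the ynolate 17. The alternative from an ester by homologation would need a base-sensitive β,γ-unsaturated ester. The forward step must deprotonate only the acetylenic C–H of the skipped enyne.

**Siloxyalkyne, C–C bond (16 ⇒ 14 + 15).** The propargylic–allylic bond is cut to prenyl bromide 14 and ethynylmagnesium bromide 15, both commercial. The coupling must take place at the primary end of the allyl system.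

**Diazo group (13 ⇒ 11).** The C=N2 unit is removed to leave the methyl ketone 11. Acylation of diazomethane by an enynoyl chloride is the neighbouring option, but conjugated acid chlorides add diazomethane across the alkene. Diazo transfer to the activated ketone (through 12) avoids this.

**Enone alkene (11 ⇒ 8 + 9).** The C3=C4 bond of the hexenynone is cut to the acetonyl ylide 9 and an ynal 10, which is generated from the propargylic alcohol 8 and trapped in the same flask. A stabilised ylide is required to give the (E)-alkene.

**Aryl–alkyne bond (8 ⇒ 6 + 7).** The C1'–C(sp) bond is cut to aryl iodide 6 and prop-2-yn-1-ol 7. A Sonogashira coupling puts a slim sp carbon, not an arene, onto the crowded C1'. It must tolerate two ortho CH2 groups.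

**Prenyl groups of ring C (6 ⇒ 5 ⇒ 4).** After removal of the silyl groups, both aryl–CH2 bonds are cut by a two-fold retro-Claisen step to the bis(1,1-dimethylallyl) ether 4. Direct C-prenylation of a resorcinol gives mixtures, and metalation goes between the oxygens, whereas the rearrangement delivers the group from oxygen to an ortho carbon. The forward reaction must choose the ortho carbon next to iodine over the one between the oxygens. The other oxygen (para-directing) and the iodine (electron-withdrawing, meta to the migrating oxygen) both push that way.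

**Ether bonds (4 ⇒ 3 ⇒ 1 + 2).** The two tertiary O–C bonds are cut to 5-iodoresorcinol 1 and two molecules of the propargylic chloride 2, by way of the bis(propargyl) ether 3. The tertiary allyl ether cannot be made by SN2 chemistry, so copper-catalysed propargylation at both hydroxyls followed by semihydrogenation is used.

## Roads not taken

Alternative 1: The cut is at three bonds that meet at ring C: C1'–C2 and the two aryl–CH2 bonds at C2' and C6'.
- Forward key step: 1-iodo-3,5-bis(methoxymethoxy)benzene A1 would be alkylated at both ortho C–H bonds by two molecules of (2-bromoethoxy)(tert-butyl)dimethylsilane A2 under Pd(OAc)2, norbornene, PPh3 and Cs2CO3 (Catellani reaction). The aryl–palladium species would then be intercepted at the ipso carbon by 2-[6-(methoxymethoxy)-7-(3-methylbut-2-enyl)-1-benzofuran-2-yl]-4,4,5,5-tetramethyl-1,3,2-dioxaborolane A3. The product would be 2-{2,6-bis[2-(tert-butyldimethylsilyloxy)ethyl]-3,5-bis(methoxymethoxy)phenyl}-6-(methoxymethoxy)-7-(3-methylbut-2-enyl)benzofuran A4; no ring closes.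
- Merits: three C–C bonds form in one flask, the pattern of ring C is dictated by the iodide without regiochemical doubt, and rings A and B are made separately.
- Weak points: each ortho C–H bond of A1 lies between the iodide and an acetal oxygen, a buttressed position where palladacycle formation and the second alkylation are expected to be slow. A3 belongs to a class of boronates that protodeboronate readily, and it must couple at a doubly ortho-alkylated aryl–palladium centre. A4 is still far from 25: both silyloxyethyl arms must be unmasked, oxidised to enolisable arylacetaldehydes and olefinated, and three acetals must be removed with acid beside three o-prenylphenols.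
- Comparison: in regiochemical certainty at ring C this road is better than the chosen plan, whose double Claisen rearrangement (step 3) has only a bias in its favour. The chosen plan sets against it a C2–C1' junction that is never formed by coupling at a crowded carbon, prenyl groups that are installed as such, and a deprotection by fluoride alone.

Alternative 2: Ring C is cut at C1'–C2' and C1'–C6', so that C1' comes from an ester carbonyl and the other five ring carbons from a symmetric β-diketone.
- Forward key step: the dianion of 2,12-dimethyltrideca-2,11-diene-6,8-dione A5 (two equivalents of LiN(iPr)2) would be acylated at a terminal carbon by methyl 6-(methoxymethoxy)-7-(3-methylbut-2-enyl)-1-benzofuran-2-carboxylate A6. The resulting 1-[6-(methoxymethoxy)-7-(3-methylbut-2-enyl)-1-benzofuran-2-yl]-9-methyl-2-(3-methylbut-2-enyl)dec-8-ene-1,3,5-trione A7 would be closed in the same flask by KOH through aldol condensation onto the aryl ketone. This gives 2-[3,5-dihydroxy-2,6-bis(3-methylbut-2-enyl)phenyl]-6-(methoxymethoxy)-7-(3-methylbut-2-enyl)benzofuran A8.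
- Merits: on paper this is the shortest road. A5 is simple and symmetric, both prenyl groups and both hydroxyls of ring C are in place by construction, and A8 is one deprotection from 25.
- Weak points: the ring closure needs a secondary carbanion to attack a conjugated, hindered heteroaryl ketone and build the fully flanked C1'. A7 is more acidic than A5, so the acylation stalls unless a third equivalent of base is supplied. Hydroxide can cleave the β-dicarbonyl units of A7 by retro-Claisen reaction, and O-cyclisation to pyranones competes. The methoxymethyl ether of A8 must be removed with acid beside three o-prenylphenols.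
- Comparison: if the annulation worked, this road would beat the chosen plan in step count. The chosen plan sets against it a ring construction by pericyclic steps under neutral conditions, with regiochemistry fixed by polarity and with close precedent in type, and an end game free of acid.

Alternative 3: Ring A is cut at C3a–C4, leaving a 2,5-disubstituted furan that already carries ring C.
- Forward key step: silylation of (1E)-4-{5-[3,5-bis(tert-butyldimethylsilyloxy)-2,6-bis(3-methylbut-2-enyl)phenyl]furan-2-yl}-1-(dimethylamino)-7-methylocta-1,6-dien-3-one A9 with tBuMe2SiOTf and NEt3 would give (1E,3E)-4-{5-[3,5-bis(tert-butyldimethylsilyloxy)-2,6-bis(3-methylbut-2-enyl)phenyl]furan-2-yl}-3-(tert-butyldimethylsilyloxy)-N,N,7-trimethylocta-1,3,6-trien-1-amine A10, whose furan double bond serves as the third alkene. Heating would bring about six-electron electrocyclisation onto the furan β-carbon, and loss of HNMe2 would aromatise ring A to the tris(tert-butyldimethylsilyl) ether of 25, A11.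
- Merits: A11 is one fluoride treatment from the target, no light is needed, and the oxygen at C6 and the prenyl group at C7 are placed by the skeleton of A9.
- Weak points: the closure must give up the aromaticity of the furan in the transition state, and no close precedent exists for furan-terminated amino siloxy trienes. It needs the tetrasubstituted enol ether of A10 with furan and aminovinyl group cis, which the silylation does not control. A9 itself requires the crowded C2–C1' bond to be made by cross-coupling onto a doubly ortho-prenylated arene.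
- Comparison: this road ends closer to 25 than the chosen plan, since A11 needs no cyclisation, and it avoids photochemistry. The chosen plan sets against it a key step of established type, linear fragments that are easy to make, and a C2–C1' junction that arises from an alkyne.

Key step: step 10

Remark on the chemistry: 25 has no stereocentre and each of its alkenes ends in two methyl groups, so no configuration has to be set. Cyclobutenone 20 and cyclohexadienone 22 are transient racemates whose stereocentres vanish.

## Route

Step 1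
Reactants: 1 5-iodobenzene-1,3-diol; 2 3-chloro-3-methylbut-1-yne
Product: 3 1-iodo-3,5-bis[(2-methylbut-3-yn-2-yl)oxy]benzene
Conditions: 2 (2.4 equiv in all), CuCl2·2H2O (1 mol %), DBU (2.6 equiv), MeCN, 0 °C
Reagents that add atoms: 3-chloro-3-methylbut-1-yne, C#CC(C)(C)Cl (second equivalent of 2 for the second hydroxyl)
Why: Copper-catalysed O-propargylation of phenols with a tertiary propargylic chloride (through a copper allenylidene) is the standard entry to aryl 1,1-dimethylpropargyl ethers; both hydroxyls of 1 react, so two equivalents of 2 are consumed, and at 0 °C neither the C–I bond nor the ethers, which would close to chromenes on heating, are at risk.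

Step 2
Reactants: 3 1-iodo-3,5-bis[(2-methylbut-3-yn-2-yl)oxy]benzene
Product: 4 1-iodo-3,5-bis[(2-methylbut-3-en-2-yl)oxy]benzene
Conditions: H2 (1 atm), Pd/CaCO3 poisoned with Pb(OAc)2 (Lindlar catalyst), quinoline, EtOAc, 20 °C, stopped after two equivalents of H2
Reagents that add atoms: none
Why: Lindlar semihydrogenation of the two terminal alkynes should stop at the alkenes on the poisoned surface, which is also too inactive to hydrogenolyse the aryl iodide at 20 °C.

Step 3
Reactants: 4 1-iodo-3,5-bis[(2-methylbut-3-en-2-yl)oxy]benzene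
Product: 5 5-iodo-4,6-bis(3-methylbut-2-enyl)benzene-1,3-diol
Conditions: PhNEt2, 140 °C, argon
Reagents that add atoms: none
Why: Two aromatic Claisen ([3,3]-sigmatropic) rearrangements, each followed by tautomerisation, turn the tertiary allyl ethers into ortho prenyl groups; the para-directing second oxygen and the electron-withdrawing iodine both favour the ortho carbon next to iodine over the carbon between the oxygens, so the symmetric isomer should dominate and is separated from the unsymmetrical one, while the amine solvent keeps the o-prenylphenols from closing to chromans.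

Step 4
Reactants: 5 5-iodo-4,6-bis(3-methylbut-2-enyl)benzene-1,3-diol
Product: 6 1,5-bis(tert-butyldimethylsilyloxy)-3-iodo-2,4-bis(3-methylbut-2-enyl)benzene
Conditions: t-BuMe2SiCl (2.5 equiv), imidazole (5 equiv), DMF, 20 °C
Reagents that add atoms: tert-butyldimethylsilyl chloride, CC(C)(C)[Si](C)(C)Cl
Why: Standard silylation of both phenols; the aryl silyl ethers should tolerate the amine bases, MnO2, the amide base at −78 °C and light of the later steps and fall to fluoride at the end.

Step 5
Reactants: 6 1,5-bis(tert-butyldimethylsilyloxy)-3-iodo-2,4-bis(3-methylbut-2-enyl)benzene; 7 prop-2-yn-1-ol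
Product: 8 3-[3,5-bis(tert-butyldimethylsilyloxy)-2,6-bis(3-methylbut-2-enyl)phenyl]prop-2-yn-1-ol
Conditions: PdCl2(PPh3)2 (5 mol %), CuI (10 mol %), Et3N, THF, 60 °C, degassed
Reagents that add atoms: none
Why: Sonogashira coupling; zerovalent palladium inserts into aryl iodides even between two ortho CH2 groups, the incoming carbon is a slim sp centre, and the free primary alcohol and the silyl ethers are inert to the amine base.

Step 6
Reactants: 8 3-[3,5-bis(tert-butyldimethylsilyloxy)-2,6-bis(3-methylbut-2-enyl)phenyl]prop-2-yn-1-ol; 9 1-(triphenylphosphoranylidene)propan-2-one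
Product: 11 (3E)-6-[3,5-bis(tert-butyldimethylsilyloxy)-2,6-bis(3-methylbut-2-enyl)phenyl]hex-3-en-5-yn-2-one, via ynal 10 (not isolated)
Conditions: activated MnO2 (10 equiv), CH2Cl2, 20–40 °C
Reagents that add atoms: none
Why: Tandem oxidation–Wittig olefination: MnO2 oxidises the propargylic alcohol to ynal 10, which the acetyl-stabilised ylide traps as it forms, so the sensitive ynal is never handled; stabilised ylides give the (E)-alkene.

Step 7
Reactants: 11 (3E)-6-[3,5-bis(tert-butyldimethylsilyloxy)-2,6-bis(3-methylbut-2-enyl)phenyl]hex-3-en-5-yn-2-one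
Product: 13 (3E)-1-diazo-6-[3,5-bis(tert-butyldimethylsilyloxy)-2,6-bis(3-methylbut-2-enyl)phenyl]hex-3-en-5-yn-2-one, via trifluoroacetyl diketone 12 (not isolated)
Conditions: LiN(SiMe3)2, THF, −78 °C; CF3CO2CH2CF3; aq. HCl work-up; then MeSO2N3, Et3N, H2O, MeCN, 20 °C, in the dark
Reagents that add atoms: methanesulfonyl azide, CS(=O)(=O)N=[N+]=[N-] (both diazo nitrogens); 2,2,2-trifluoroethyl trifluoroacetate, O=C(OCC(F)(F)F)C(F)(F)F (its CF3CO group is carried by 12 only)
Why: Detrifluoroacetylative diazo transfer: the kinetic lithium enolate of the methyl ketone is C-acylated to diketone 12, which takes the diazo group from the sulfonyl azide under Et3N and loses the trifluoroacetyl group as the N-sulfonyl amide; this is the standard route to α′-diazo enones and avoids acid chlorides and diazomethane.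

Step 8
Reactants: 14 1-bromo-3-methylbut-2-ene; 15 ethynylmagnesium bromide
Product: 16 5-methylhex-4-en-1-yne
Conditions: CuBr·SMe2 (5 mol %), THF, 0 → 20 °C, 15 in excess
Reagents that add atoms: none
Why: Copper-catalysed coupling of an alkynyl Grignard reagent with a primary allylic bromide; attack at the unhindered CH2 end gives the skipped enyne, and the excess of 15 suppresses double coupling.

Step 9
Reactants: 16 5-methylhex-4-en-1-yne
Product: 18 triisopropyl[(5-methylhex-4-en-1-yn-1-yl)oxy]silane, via lithium ynolate 17 (not isolated)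
Conditions: n-BuLi, THF, −78 °C; LiOOt-Bu (from t-BuOOH and LiN(SiMe3)2), −78 → 0 °C; iPr3SiOSO2CF3, −78 → 0 °C
Reagents that add atoms: tert-butyl hydroperoxide, CC(C)(C)OO (the ynol oxygen); triisopropylsilyl trifluoromethanesulfonate, CC(C)[Si](C(C)C)(C(C)C)OS(=O)(=O)C(F)(F)F
Why: Oxidation of a lithium acetylide by lithium tert-butyl peroxide (electrophilic oxygen transfer) gives ynolate 17, which the bulky silyl triflate silylates on oxygen, the known route to triisopropylsilyl ynol ethers; one equivalent of n-BuLi at −78 °C removes only the acetylenic proton.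

Step 10
Reactants: 13 (3E)-1-diazo-6-[3,5-bis(tert-butyldimethylsilyloxy)-2,6-bis(3-methylbut-2-enyl)phenyl]hex-3-en-5-yn-2-one; 18 triisopropyl[(5-methylhex-4-en-1-yn-1-yl)oxy]silane
Product: 23 2-{[3,5-bis(tert-butyldimethylsilyloxy)-2,6-bis(3-methylbut-2-enyl)phenyl]ethynyl}-6-(3-methylbut-2-enyl)-5-(triisopropylsilyloxy)phenol, via vinylketene 19 (not isolated), via cyclobutenone 20 (not isolated), via dienylketene 21 (not isolated), via cyclohexadienone 22 (not isolated)
Conditions: 18 (1.5 equiv), hν (Hg lamp through Pyrex, λ > 300 nm), ClCH2CH2Cl (dilute, degassed), 20 °C; then 80 °C in the dark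
Reagents that add atoms: none
Why: This is the Danheiser benzannulation in its photochemical Wolff form, the known reaction of α′-diazo enones with 1-siloxyalkynes. Light expels N2 from 13 and the alkenyl group shifts from the carbonyl carbon to the diazo carbon (C4–C5), giving vinylketene 19. The prenyl-bearing carbon of 18, the nucleophilic end of the ynol ether, bonds to the ketene carbonyl carbon (C7–C7a) and the siloxy carbon to the ketene α-carbon (C5–C6) in a regiospecific [2+2] cycloaddition that gives cyclobutenone 20. Reversible four-electron electrocyclic opening of 20, completed by heating in the dark, gives dienylketene 21, and ring A closes by thermal disrotatory six-electron electrocyclisation between the ketene carbon and the alkyne-bearing alkene carbon (C3a–C7a); cyclohexadienone 22 then tautomerises to 23. No stereocentre is created for good, since the sp3 carbons of 20 and 22 are racemic and are flattened on ring opening and on aromatisation. The step needs regioselectivity, which the matched polarity of ketene and siloxyalkyne secures (prenyl on C7 between the free C7a hydroxyl and the silylated C6 oxygen, alkynyl arm on C3a), and chemoselectivity, which follows because only the electron-rich ynol ether, not the arylalkyne or the prenyl alkenes, is ketenophilic. The (E)-alkene turns the alkynyl group outward in the closure; should light isomerise it, the slim linear alkynyl group can still turn inward and both isomers should converge on 23, so the design does not hinge on the geometry. Pyrex-filtered light, dilution and an excess of 18 are chosen to limit excitation of the aryl enynone chromophore, photodimerisation and capture of 19 by the product phenol.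

Step 11
Reactants: 23 2-{[3,5-bis(tert-butyldimethylsilyloxy)-2,6-bis(3-methylbut-2-enyl)phenyl]ethynyl}-6-(3-methylbut-2-enyl)-5-(triisopropylsilyloxy)phenol
Product: 25 5-[6-hydroxy-7-(3-methylbut-2-enyl)-1-benzofuran-2-yl]-4,6-bis(3-methylbut-2-enyl)benzene-1,3-diol, via tetraol alkyne 24 (not isolated)
Conditions: Bu4NF (6 equiv), THF, 0 → 65 °C, argon; then AcOH
Reagents that add atoms: none
Why: Fluoride cleaves the three aryl silyl ethers to 24, and on heating the fluoride and phenoxide base drives the 5-endo-dig addition of the C7a oxygen to the alkyne carbon that carries ring C (base-mediated cycloisomerisation of an o-alkynylphenol), closing furan ring B; basic conditions are chosen because acid or electrophilic metals would close the o-prenylphenols to chromans or engage the prenyl alkenes with the alkyne.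

## Compound list

1 | 5-iodobenzene-1,3-diol | Oc1cc(O)cc(I)c1 | starting material
2 | 3-chloro-3-methylbut-1-yne | C#CC(C)(C)Cl | starting material
3 | 1-iodo-3,5-bis[(2-methylbut-3-yn-2-yl)oxy]benzene | C#CC(C)(C)Oc1cc(I)cc(OC(C)(C)C#C)c1 | intermediate
4 | 1-iodo-3,5-bis[(2-methylbut-3-en-2-yl)oxy]benzene | C=CC(C)(C)Oc1cc(I)cc(OC(C)(C)C=C)c1 | intermediate
5 | 5-iodo-4,6-bis(3-methylbut-2-enyl)benzene-1,3-diol | Oc1cc(O)c(CC=C(C)C)c(I)c1CC=C(C)C | intermediate
6 | 1,5-bis(tert-butyldimethylsilyloxy)-3-iodo-2,4-bis(3-methylbut-2-enyl)benzene | CC(C)=CCc1c(I)c(CC=C(C)C)c(O[Si](C)(C)C(C)(C)C)cc1O[Si](C)(C)C(C)(C)C | intermediate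
7 | prop-2-yn-1-ol | OCC#C | starting material
8 | 3-[3,5-bis(tert-butyldimethylsilyloxy)-2,6-bis(3-methylbut-2-enyl)phenyl]prop-2-yn-1-ol | OCC#Cc1c(CC=C(C)C)c(O[Si](C)(C)C(C)(C)C)cc(O[Si](C)(C)C(C)(C)C)c1CC=C(C)C | intermediate
9 | 1-(triphenylphosphoranylidene)propan-2-one | CC(=O)C=P(c1ccccc1)(c1ccccc1)c1ccccc1 | starting material
10 | 3-[3,5-bis(tert-butyldimethylsilyloxy)-2,6-bis(3-methylbut-2-enyl)phenyl]prop-2-ynal (formed in the flask) | O=CC#Cc1c(CC=C(C)C)c(O[Si](C)(C)C(C)(C)C)cc(O[Si](C)(C)C(C)(C)C)c1CC=C(C)C | intermediate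
11 | (3E)-6-[3,5-bis(tert-butyldimethylsilyloxy)-2,6-bis(3-methylbut-2-enyl)phenyl]hex-3-en-5-yn-2-one | CC(=O)/C=C/C#Cc1c(CC=C(C)C)c(O[Si](C)(C)C(C)(C)C)cc(O[Si](C)(C)C(C)(C)C)c1CC=C(C)C | intermediate
12 | (5E)-8-[3,5-bis(tert-butyldimethylsilyloxy)-2,6-bis(3-methylbut-2-enyl)phenyl]-1,1,1-trifluorooct-5-en-7-yne-2,4-dione (formed in the flask) | O=C(CC(=O)/C=C/C#Cc1c(CC=C(C)C)c(O[Si](C)(C)C(C)(C)C)cc(O[Si](C)(C)C(C)(C)C)c1CC=C(C)C)C(F)(F)F | intermediate
13 | (3E)-1-diazo-6-[3,5-bis(tert-butyldimethylsilyloxy)-2,6-bis(3-methylbut-2-enyl)phenyl]hex-3-en-5-yn-2-one | [N-]=[N+]=CC(=O)/C=C/C#Cc1c(CC=C(C)C)c(O[Si](C)(C)C(C)(C)C)cc(O[Si](C)(C)C(C)(C)C)c1CC=C(C)C | intermediate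
14 | 1-bromo-3-methylbut-2-ene | CC(C)=CCBr | starting material
15 | ethynylmagnesium bromide | C#C[Mg]Br | starting material
16 | 5-methylhex-4-en-1-yne | C#CCC=C(C)C | intermediate
17 | lithium 5-methylhex-4-en-1-yn-1-olate (formed in the flask) | [Li+].[O-]C#CCC=C(C)C | intermediate
18 | triisopropyl[(5-methylhex-4-en-1-yn-1-yl)oxy]silane | CC(C)=CCC#CO[Si](C(C)C)(C(C)C)C(C)C | intermediate
19 | (3E)-6-[3,5-bis(tert-butyldimethylsilyloxy)-2,6-bis(3-methylbut-2-enyl)phenyl]hexa-1,3-dien-5-yn-1-one (vinylketene, formed in the flask) | O=C=C/C=C/C#Cc1c(CC=C(C)C)c(O[Si](C)(C)C(C)(C)C)cc(O[Si](C)(C)C(C)(C)C)c1CC=C(C)C | intermediate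
20 | 4-{(1E)-4-[3,5-bis(tert-butyldimethylsilyloxy)-2,6-bis(3-methylbut-2-enyl)phenyl]but-1-en-3-ynyl}-2-(3-methylbut-2-enyl)-3-(triisopropylsilyloxy)cyclobut-2-en-1-one (racemic, formed in the flask) | O=C1C(CC=C(C)C)=C(O[Si](C(C)C)(C(C)C)C(C)C)C1/C=C/C#Cc1c(CC=C(C)C)c(O[Si](C)(C)C(C)(C)C)cc(O[Si](C)(C)C(C)(C)C)c1CC=C(C)C | intermediate
21 | (3E,5E)-8-[3,5-bis(tert-butyldimethylsilyloxy)-2,6-bis(3-methylbut-2-enyl)phenyl]-2-(3-methylbut-2-enyl)-3-(triisopropylsilyloxy)octa-1,3,5-trien-7-yn-1-one (dienylketene, formed in the flask) | O=C=C(CC=C(C)C)/C(O[Si](C(C)C)(C(C)C)C(C)C)=C\C=C\C#Cc1c(CC=C(C)C)c(O[Si](C)(C)C(C)(C)C)cc(O[Si](C)(C)C(C)(C)C)c1CC=C(C)C | intermediate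
22 | 6-{[3,5-bis(tert-butyldimethylsilyloxy)-2,6-bis(3-methylbut-2-enyl)phenyl]ethynyl}-2-(3-methylbut-2-enyl)-3-(triisopropylsilyloxy)cyclohexa-2,4-dien-1-one (racemic, formed in the flask) | O=C1C(CC=C(C)C)=C(O[Si](C(C)C)(C(C)C)C(C)C)C=CC1C#Cc1c(CC=C(C)C)c(O[Si](C)(C)C(C)(C)C)cc(O[Si](C)(C)C(C)(C)C)c1CC=C(C)C | intermediate
23 | 2-{[3,5-bis(tert-butyldimethylsilyloxy)-2,6-bis(3-methylbut-2-enyl)phenyl]ethynyl}-6-(3-methylbut-2-enyl)-5-(triisopropylsilyloxy)phenol | Oc1c(CC=C(C)C)c(O[Si](C(C)C)(C(C)C)C(C)C)ccc1C#Cc1c(CC=C(C)C)c(O[Si](C)(C)C(C)(C)C)cc(O[Si](C)(C)C(C)(C)C)c1CC=C(C)C | intermediate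
24 | 4-{[3,5-dihydroxy-2,6-bis(3-methylbut-2-enyl)phenyl]ethynyl}-2-(3-methylbut-2-enyl)benzene-1,3-diol (formed in the flask) | Oc1c(CC=C(C)C)c(O)ccc1C#Cc1c(CC=C(C)C)c(O)cc(O)c1CC=C(C)C | intermediate
25 | 5-[6-hydroxy-7-(3-methylbut-2-enyl)-1-benzofuran-2-yl]-4,6-bis(3-methylbut-2-enyl)benzene-1,3-diol | CC(C)=CCc1c(O)cc(O)c(CC=C(C)C)c1-c1cc2ccc(O)c(CC=C(C)C)c2o1 | target

## Step count and risks

Total: 11 steps. Longest linear sequence: 9 steps (steps 1–7, 10 and 11, from 1). The siloxyalkyne branch (steps 8 and 9) joins at step 10.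

**Key step (step 10).** The aryl-conjugated enynone chromophore of 13 absorbs more strongly than the diazoketone band. Photoisomerisation, photodimerisation and inner-filter slowing may therefore outrun the Wolff shift, and the accumulating phenol may drain the vinylketene by acylation. The fallback moves the benzannulation ahead of the fragment union, so that the light-driven step runs on a small silyl-capped enyne and ring C arrives afterwards. It sets out from ylide 9, siloxyalkyne 18 and aryl iodide 6 and comes back at 23. Wittig reaction of purchased 3-(trimethylsilyl)prop-2-ynal F1 with 9 should give (3E)-6-(trimethylsilyl)hex-3-en-5-yn-2-one F2. Trifluoroacetylation as in step 7 gives (5E)-1,1,1-trifluoro-8-(trimethylsilyl)oct-5-en-7-yne-2,4-dione F3, and diazo transfer gives (3E)-1-diazo-6-(trimethylsilyl)hex-3-en-5-yn-2-one F4. Irradiation of F4 with 18 and heating should lead through the vinylketene (3E)-6-(trimethylsilyl)hexa-1,3-dien-5-yn-1-one F5, the cyclobutenone 2-(3-methylbut-2-enyl)-3-(triisopropylsilyloxy)-4-[(1E)-4-(trimethylsilyl)but-1-en-3-ynyl]cyclobut-2-en-1-one F6, the dienylketene (3E,5E)-2-(3-methylbut-2-enyl)-3-(triisopropylsilyloxy)-8-(trimethylsilyl)octa-1,3,5-trien-7-yn-1-one F7 and the cyclohexadienone 2-(3-methylbut-2-enyl)-3-(triisopropylsilyloxy)-6-[(trimethylsilyl)ethynyl]cyclohexa-2,4-dien-1-one F8 to 2-(3-methylbut-2-enyl)-3-(triisopropylsilyloxy)-6-[(trimethylsilyl)ethynyl]phenol F9. K2CO3 in MeOH at 0 °C removes the C-silyl group to give 6-ethynyl-2-(3-methylbut-2-enyl)-3-(triisopropylsilyloxy)phenol F10. Sonogashira coupling of F10 with 6 (PdCl2(PPh3)2, CuI, Et3N, 60 °C) then gives 23.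

**Step 3.** The rearrangement may scatter, with part of the allyl groups migrating to the carbon between the two oxygens, and the tertiary ether may ionise and lose isoprene, so that the symmetric isomer is obtained in poor amount. The fallback puts the two prenyl groups on by cross-coupling at positions fixed by electrophilic bromination. It sets out from 1 and comes back at 8. Silylation of 1 (t-BuMe2SiCl, imidazole) gives 1,3-bis(tert-butyldimethylsilyloxy)-5-iodobenzene F11. Sonogashira coupling with 7 gives 3-[3,5-bis(tert-butyldimethylsilyloxy)phenyl]prop-2-yn-1-ol F12. N-Bromosuccinimide in MeCN should brominate the two ring carbons that are para to one silyloxy group and ortho to the other (the carbon between the two silyloxy groups is shielded by both), giving 3-[2,6-dibromo-3,5-bis(tert-butyldimethylsilyloxy)phenyl]prop-2-yn-1-ol F13. A two-fold linear-selective Negishi coupling with (3-methylbut-2-enyl)zinc bromide F14 (made from 14 and zinc and used in excess; Pd(OAc)2 with the biarylphosphine CPhos) should then give 8.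

**Step 11.** Desilylation is fast, and the electron-rich phenoxides of 24, above all the oxygen para to the alkyne, may slow the 5-endo-dig closure so that the reaction stalls at 24. Air oxidation of the polyphenoxide under hot basic conditions is a second hazard. The fallback closes the ring before the silyl groups are removed. It sets out from 23 and comes back at 25. CuI (10 mol %) with Et3N in DMF at 80 °C, conditions under which o-alkynylphenols close to benzofurans through the copper phenoxide, should give 2-[3,5-bis(tert-butyldimethylsilyloxy)-2,6-bis(3-methylbut-2-enyl)phenyl]-7-(3-methylbut-2-enyl)-6-(triisopropylsilyloxy)-1-benzofuran F15. Bu4NF buffered with AcOH in THF at 0 °C then gives 25.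

**Step 5.** Oxidative addition at the electron-rich C–I bond between two ortho CH2 groups may be slow, so that copper-mediated homocoupling consumes 7 and conversion of 6 stays incomplete. The fallback carries out the coupling before the ring becomes crowded. It sets out from 4 and comes back at 8. Sonogashira coupling of 4 with 7 gives 3-{3,5-bis[(2-methylbut-3-en-2-yl)oxy]phenyl}prop-2-yn-1-ol F16. Double Claisen rearrangement as in step 3, now next to a slim and still electron-withdrawing alkynyl group, gives 5-(3-hydroxyprop-1-ynyl)-4,6-bis(3-methylbut-2-enyl)benzene-1,3-diol F17. Three-fold silylation gives 1,5-bis(tert-butyldimethylsilyloxy)-3-[3-(tert-butyldimethylsilyloxy)prop-1-ynyl]-2,4-bis(3-methylbut-2-enyl)benzene F18. Pyridinium p-toluenesulfonate in MeOH, which cleaves the alkyl silyl ether but not the aryl silyl ethers, gives 8.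

## Further compounds

F1 | step 10 | 3-(trimethylsilyl)prop-2-ynal (purchased) | O=CC#C[Si](C)(C)C
F2 | step 10 | (3E)-6-(trimethylsilyl)hex-3-en-5-yn-2-one | CC(=O)/C=C/C#C[Si](C)(C)C
F3 | step 10 | (5E)-1,1,1-trifluoro-8-(trimethylsilyl)oct-5-en-7-yne-2,4-dione | O=C(CC(=O)/C=C/C#C[Si](C)(C)C)C(F)(F)F
F4 | step 10 | (3E)-1-diazo-6-(trimethylsilyl)hex-3-en-5-yn-2-one | [N-]=[N+]=CC(=O)/C=C/C#C[Si](C)(C)C
F5 | step 10 | (3E)-6-(trimethylsilyl)hexa-1,3-dien-5-yn-1-one | O=C=C/C=C/C#C[Si](C)(C)C
F6 | step 10 | 2-(3-methylbut-2-enyl)-3-(triisopropylsilyloxy)-4-[(1E)-4-(trimethylsilyl)but-1-en-3-ynyl]cyclobut-2-en-1-one (racemic) | O=C1C(CC=C(C)C)=C(O[Si](C(C)C)(C(C)C)C(C)C)C1/C=C/C#C[Si](C)(C)C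
F7 | step 10 | (3E,5E)-2-(3-methylbut-2-enyl)-3-(triisopropylsilyloxy)-8-(trimethylsilyl)octa-1,3,5-trien-7-yn-1-one | O=C=C(CC=C(C)C)/C(O[Si](C(C)C)(C(C)C)C(C)C)=C\C=C\C#C[Si](C)(C)C
F8 | step 10 | 2-(3-methylbut-2-enyl)-3-(triisopropylsilyloxy)-6-[(trimethylsilyl)ethynyl]cyclohexa-2,4-dien-1-one (racemic) | O=C1C(CC=C(C)C)=C(O[Si](C(C)C)(C(C)C)C(C)C)C=CC1C#C[Si](C)(C)C
F9 | step 10 | 2-(3-methylbut-2-enyl)-3-(triisopropylsilyloxy)-6-[(trimethylsilyl)ethynyl]phenol | Oc1c(CC=C(C)C)c(O[Si](C(C)C)(C(C)C)C(C)C)ccc1C#C[Si](C)(C)C
F10 | step 10 | 6-ethynyl-2-(3-methylbut-2-enyl)-3-(triisopropylsilyloxy)phenol | Oc1c(CC=C(C)C)c(O[Si](C(C)C)(C(C)C)C(C)C)ccc1C#C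
F11 | step 3 | 1,3-bis(tert-butyldimethylsilyloxy)-5-iodobenzene | CC(C)(C)[Si](C)(C)Oc1cc(I)cc(O[Si](C)(C)C(C)(C)C)c1
F12 | step 3 | 3-[3,5-bis(tert-butyldimethylsilyloxy)phenyl]prop-2-yn-1-ol | OCC#Cc1cc(O[Si](C)(C)C(C)(C)C)cc(O[Si](C)(C)C(C)(C)C)c1
F13 | step 3 | 3-[2,6-dibromo-3,5-bis(tert-butyldimethylsilyloxy)phenyl]prop-2-yn-1-ol | OCC#Cc1c(Br)c(O[Si](C)(C)C(C)(C)C)cc(O[Si](C)(C)C(C)(C)C)c1Br
F14 | step 3 | (3-methylbut-2-enyl)zinc bromide | CC(C)=CC[Zn]Br
F15 | step 11 | 2-[3,5-bis(tert-butyldimethylsilyloxy)-2,6-bis(3-methylbut-2-enyl)phenyl]-7-(3-methylbut-2-enyl)-6-(triisopropylsilyloxy)-1-benzofuran | CC(C)=CCc1c(O[Si](C)(C)C(C)(C)C)cc(O[Si](C)(C)C(C)(C)C)c(CC=C(C)C)c1-c1cc2ccc(O[Si](C(C)C)(C(C)C)C(C)C)c(CC=C(C)C)c2o1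
F16 | step 5 | 3-{3,5-bis[(2-methylbut-3-en-2-yl)oxy]phenyl}prop-2-yn-1-ol | OCC#Cc1cc(OC(C)(C)C=C)cc(OC(C)(C)C=C)c1
F17 | step 5 | 5-(3-hydroxyprop-1-ynyl)-4,6-bis(3-methylbut-2-enyl)benzene-1,3-diol | OCC#Cc1c(CC=C(C)C)c(O)cc(O)c1CC=C(C)C
F18 | step 5 | 1,5-bis(tert-butyldimethylsilyloxy)-3-[3-(tert-butyldimethylsilyloxy)prop-1-ynyl]-2,4-bis(3-methylbut-2-enyl)benzene | CC(C)(C)[Si](C)(C)OCC#Cc1c(CC=C(C)C)c(O[Si](C)(C)C(C)(C)C)cc(O[Si](C)(C)C(C)(C)C)c1CC=C(C)C
A1 | alternative 1 | 1-iodo-3,5-bis(methoxymethoxy)benzene | COCOc1cc(I)cc(OCOC)c1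
A2 | alternative 1 | (2-bromoethoxy)(tert-butyl)dimethylsilane | BrCCO[Si](C)(C)C(C)(C)C
A3 | alternative 1 | 2-[6-(methoxymethoxy)-7-(3-methylbut-2-enyl)-1-benzofuran-2-yl]-4,4,5,5-tetramethyl-1,3,2-dioxaborolane | COCOc1ccc2cc(B3OC(C)(C)C(C)(C)O3)oc2c1CC=C(C)C
A4 | alternative 1 | 2-{2,6-bis[2-(tert-butyldimethylsilyloxy)ethyl]-3,5-bis(methoxymethoxy)phenyl}-6-(methoxymethoxy)-7-(3-methylbut-2-enyl)benzofuran | COCOc1cc(OCOC)c(CCO[Si](C)(C)C(C)(C)C)c(c1CCO[Si](C)(C)C(C)(C)C)-c1cc2ccc(OCOC)c(CC=C(C)C)c2o1
A5 | alternative 2 | 2,12-dimethyltrideca-2,11-diene-6,8-dione | CC(C)=CCCC(=O)CC(=O)CCC=C(C)C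
A6 | alternative 2 | methyl 6-(methoxymethoxy)-7-(3-methylbut-2-enyl)-1-benzofuran-2-carboxylate | COCOc1ccc2cc(C(=O)OC)oc2c1CC=C(C)C
A7 | alternative 2 | 1-[6-(methoxymethoxy)-7-(3-methylbut-2-enyl)-1-benzofuran-2-yl]-9-methyl-2-(3-methylbut-2-enyl)dec-8-ene-1,3,5-trione (racemic) | COCOc1ccc2cc(C(=O)C(CC=C(C)C)C(=O)CC(=O)CCC=C(C)C)oc2c1CC=C(C)C
A8 | alternative 2 | 2-[3,5-dihydroxy-2,6-bis(3-methylbut-2-enyl)phenyl]-6-(methoxymethoxy)-7-(3-methylbut-2-enyl)benzofuran | CC(C)=CCc1c(O)cc(O)c(CC=C(C)C)c1-c1cc2ccc(OCOC)c(CC=C(C)C)c2o1
A9 | alternative 3 | (1E)-4-{5-[3,5-bis(tert-butyldimethylsilyloxy)-2,6-bis(3-methylbut-2-enyl)phenyl]furan-2-yl}-1-(dimethylamino)-7-methylocta-1,6-dien-3-one (racemic) | CN(C)/C=C/C(=O)C(CC=C(C)C)c1ccc(o1)-c1c(CC=C(C)C)c(O[Si](C)(C)C(C)(C)C)cc(O[Si](C)(C)C(C)(C)C)c1CC=C(C)C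
A10 | alternative 3 | (1E,3E)-4-{5-[3,5-bis(tert-butyldimethylsilyloxy)-2,6-bis(3-methylbut-2-enyl)phenyl]furan-2-yl}-3-(tert-butyldimethylsilyloxy)-N,N,7-trimethylocta-1,3,6-trien-1-amine | CN(C)/C=C/C(O[Si](C)(C)C(C)(C)C)=C(/CC=C(C)C)c1ccc(o1)-c1c(CC=C(C)C)c(O[Si](C)(C)C(C)(C)C)cc(O[Si](C)(C)C(C)(C)C)c1CC=C(C)C
A11 | alternative 3 | 2-[3,5-bis(tert-butyldimethylsilyloxy)-2,6-bis(3-methylbut-2-enyl)phenyl]-6-(tert-butyldimethylsilyloxy)-7-(3-methylbut-2-enyl)-1-benzofuran | CC(C)=CCc1c(O[Si](C)(C)C(C)(C)C)cc(O[Si](C)(C)C(C)(C)C)c(CC=C(C)C)c1-c1cc2ccc(O[Si](C)(C)C(C)(C)C)c(CC=C(C)C)c2o1
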